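**Retrosynthetic overview**
1. Cage last: the bicyclo[2.2.2]octenone and its fused tetrahydrofuran come from an intramolecular Diels–Alder reaction of a dearomatised flavanone, a 6-methyl-6-(prenyloxy)cyclohexa-2,4-dienone. It forms cage bonds C1–C7 and C4–C8 (cage numbering: C1 bridgehead with Me, C2 ketone, C3 carbon with Me and O, C4 bridgehead with OH, C5=C6 alkene, C7 CMe2, C8 CH).
2. Carbocycle of that dienone: disconnect the bond between the ketone carbon (cage C2) and the quaternary C(Me)(O-prenyl) carbon (cage C3). This is a Claisen-type C-acylation within a dihydropyranone keto ester, run in the same flask as the cycloaddition.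
3. Enabling feature: in the keto ester the endocyclic C5=C6 bond of the 2,3-dihydropyran-4-one holds the C6 propanoate arm (acyl donor) and the C5 2-(prenyloxy)propanoyl arm (carbon nucleophile) cis and makes both C–H positions vinylogously acidic. Because the attacked carbon becomes quaternary, the new ring cannot aromatise and keeps a diene, with the O–CH2–CH=CMe2 tether on the adjacent carbon.
4. Keto ester ← 5-iodo-dihydropyranone + 2-(prenyloxy)propanal (Nozaki–Hiyama–Kishi coupling, oxidation). Dihydropyranone ← (S)-β-hydroxy Weinreb amide + dianion of methyl 2-methylacetoacetate, then cyclodehydration. The only imported stereocentre (C2, S) comes from ethyl (S)-3-hydroxy-3-phenylpropanoate.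
5. Ring order: dihydropyranone (step 3) → six-membered carbocycle by the C–C bond above (step 9) → cyclohexene and tetrahydrofuran of the cage by cycloaddition (step 9).

Key step: step 9

Remark (assumption): no useful stereocontrol is expected from the remote C2 phenyl centre in the ring-forming C-acylation of step 9, so the route assumes that the two cage diastereomers (both 2S) can be separated by chromatography; racemic ethyl lactate is used because its stereocentre is erased in step 9.

Step 1
Reactants: 1 ethyl (3S)-3-hydroxy-3-phenylpropanoate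
Product: 2 (3S)-3-hydroxy-N-methoxy-N-methyl-3-phenylpropanamide
Conditions: MeNHOMe·HCl, iPrMgCl, THF, −20 → 0 °C
Reagents that add atoms: N,O-dimethylhydroxylamine hydrochloride, CNOC.Cl
Why: Weinreb amide formation by aminolysis of the ester with the magnesium amide of N,O-dimethylhydroxylamine should leave the (S)-carbinol centre untouched, and this centre is carried unchanged to C2 of the pyranone.

Step 2
Reactants: 2 (3S)-3-hydroxy-N-methoxy-N-methyl-3-phenylpropanamide; 3 methyl 2-methyl-3-oxobutanoate
Product: 5 methyl (7S)-7-hydroxy-2-methyl-3,5-dioxo-7-phenylheptanoate, via dilithium dianion 4 (not isolated)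
Conditions: 3 (3.3 equiv), LiN(iPr)2 (6.6 equiv), THF, −78 → 0 °C; then 2, −78 → −20 °C; aq. HCl
Reagents that add atoms: none
Why: This is a Claisen-type γ-acylation of an acetoacetate dianion by a Weinreb amide, in which the hydroxyl is masked in situ as its lithium alkoxide and the chelated tetrahedral adduct survives until the quench, so over-addition and retro-aldol cleavage should be avoided; the carbinol centre is untouched and the C2 methine is an epimer mixture that becomes sp2 in step 9.

Step 3
Reactants: 5 methyl (7S)-7-hydroxy-2-methyl-3,5-dioxo-7-phenylheptanoate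
Product: 6 methyl 2-[(2S)-4-oxo-2-phenyl-3,4-dihydro-2H-pyran-6-yl]propanoate
Conditions: TFA, CH2Cl2, 0 °C → rt
Reagents that add atoms: none
Why: Acid-catalysed cyclodehydration of a δ-hydroxy-β-diketone should give the 2,3-dihydro-4H-pyran-4-one, because only attack of the C7 hydroxyl on the C3 ketone gives a six-membered ring (the C5 ketone and the ester would need four- and eight-membered rings), and the stereocentre is not involved.

Step 4
Reactants: 6 methyl 2-[(2S)-4-oxo-2-phenyl-3,4-dihydro-2H-pyran-6-yl]propanoate
Product: 7 methyl 2-[(2S)-5-iodo-4-oxo-2-phenyl-3,4-dihydro-2H-pyran-6-yl]propanoate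
Conditions: N-iodosuccinimide, MeCN, 0 °C → rt, dark
Reagents that add atoms: N-iodosuccinimide, O=C1CCC(=O)N1I
Why: Electrophilic α-iodination of a β-alkoxy enone (vinylogous ester) should occur at C5, the nucleophilic carbon of the enol ether, through an oxygen-stabilised cation that loses the C5 proton; no stereocentre is formed.

Step 5
Reactants: 8 ethyl 2-hydroxypropanoate (racemic ethyl lactate); 9 1-bromo-3-methylbut-2-ene (prenyl bromide)
Product: 10 ethyl 2-[(3-methylbut-2-en-1-yl)oxy]propanoate
Conditions: NaH, n-Bu4NI (cat.), THF–DMF, 0 °C → rt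
Reagents that add atoms: none
Why: Williamson ether synthesis (SN2 displacement of the primary allylic bromide by the lactate alkoxide) should give the prenyl ether; the racemate is used because this centre is erased in step 9.

Step 6
Reactants: 10 ethyl 2-[(3-methylbut-2-en-1-yl)oxy]propanoate
Product: 11 2-[(3-methylbut-2-en-1-yl)oxy]propanal
Conditions: iBu2AlH (DIBAL-H), CH2Cl2, −78 °C; aq. Rochelle salt
Reagents that add atoms: none
Why: Partial reduction of the ester with DIBAL-H at low temperature should stop at the aldehyde, because the aluminium hemiacetal chelated by the α-alkoxy group survives until the aqueous quench.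

Step 7
Reactants: 7 methyl 2-[(2S)-5-iodo-4-oxo-2-phenyl-3,4-dihydro-2H-pyran-6-yl]propanoate; 11 2-[(3-methylbut-2-en-1-yl)oxy]propanal
Product: 12 methyl 2-[(2S)-5-{1-hydroxy-2-[(3-methylbut-2-en-1-yl)oxy]propyl}-4-oxo-2-phenyl-3,4-dihydro-2H-pyran-6-yl]propanoate
Conditions: CrCl2 (4 equiv), NiCl2 (2 mol %), DMF, rt
Reagents that add atoms: none
Why: Nozaki–Hiyama–Kishi coupling (oxidative addition of the alkenyl iodide to zerovalent nickel, transmetalation to trivalent chromium, addition to the aldehyde) is chosen because the alkenylchromium species adds to aldehydes in the presence of the ketone and the ester; the carbinol centre forms unselectively, which is harmless since it is oxidised in step 8 and the neighbouring CH(Me) centres are erased in step 9.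

Step 8
Reactants: 12 methyl 2-[(2S)-5-{1-hydroxy-2-[(3-methylbut-2-en-1-yl)oxy]propyl}-4-oxo-2-phenyl-3,4-dihydro-2H-pyran-6-yl]propanoate
Product: 13 methyl 2-[(2S)-5-{2-[(3-methylbut-2-en-1-yl)oxy]propanoyl}-4-oxo-2-phenyl-3,4-dihydro-2H-pyran-6-yl]propanoate
Conditions: Dess–Martin periodinane, CH2Cl2, 0 °C → rt (crude 12 used at once)
Reagents that add atoms: none
Why: Dess–Martin oxidation of the secondary allylic alcohol under non-basic conditions should give the ketone without touching the prenyl ether or the C2 stereocentre, and oxidising the crude alcohol at once should keep it from lactonising onto the methyl ester.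

Step 9
Reactants: 13 methyl 2-[(2S)-5-{2-[(3-methylbut-2-en-1-yl)oxy]propanoyl}-4-oxo-2-phenyl-3,4-dihydro-2H-pyran-6-yl]propanoate
Product: 17 CNP0322161.1 (target), via enol lactone 14 (not isolated), via ketene enolate 15 (not isolated), via dienone 16 (not isolated)
Conditions: DBU (1.5 equiv), toluene (0.02 M), 70 °C; AcOH (2 equiv), aq. wash; then toluene (0.01 M), 110 °C
Reagents that add atoms: none
Why: DBU removes the propanoate α-H of 13 (vinylogous to C4=O and to the C5 acyl group), the enolate oxygen of the C5 acyl group displaces methoxide from the ester (6-exo-trig) to give enol lactone 14, and deprotonation of 14 at the now doubly vinylogous CH(Me)O-prenyl carbon triggers E1cB cleavage of the lactone C–O bond to ketene enolate 15, whose enolate carbon adds to the ketene carbon (6π electrocyclisation of an oxido-dienylketene, formally 6-endo-dig) to forge the bond between the ketone carbon and the quaternary C(Me)(O-prenyl) carbon and close the carbocycle as the stabilised enolate of 16. The closest known reaction types are the Claisen (Dieckmann) cyclisation of β-polyketo esters through their pyranone forms to acylphloroglucinols and to non-aromatisable cyclohexanetriones, the electrocyclisation of dienylketenes to cyclohexa-2,4-dienones, and the intramolecular Diels–Alder reaction of 6-alkoxycyclohexa-2,4-dienones that carry an alkenyl ether. After protonation, 16 cannot aromatise because C6 is quaternary, and on heating its diene C8=C8a–C4a=C5 should add the prenyl alkene suprafacially in a [4+2] cycloaddition that closes the cyclohexene ring of the bicyclo[2.2.2]octenone and, through the O–CH2–CH tether, the tetrahydrofuran in the fused five-membered mode (the reversed orientation would need a bridged seven-membered ring). C6 of 16 is created in the C-acylation with no useful bias from the remote C2 phenyl group, so both epimers are expected; the tether then forces the alkene onto the face that carries the ether oxygen, which sets the two bridgeheads and the ring CH relative to C6, so that (6S)-16 should give 17 and (6R)-16 its cage diastereomer, to be removed by chromatography. The step needs C- over O-acylation (secured thermodynamically, because only the C-acylated product is a strongly acidic vinylogous triketone that is trapped as its enolate, while O-acylation merely returns 14), reaction at the CH(Me)O-prenyl carbon and not E1cB opening of the pyranone at C3 (13 and 16 are present as enolates and so are protected, and in 14 the doubly vinylogous C–H is the most acidic), and cycloaddition over dimerisation (fully substituted diene, high dilution).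

**Compound list**
1 | ethyl (3S)-3-hydroxy-3-phenylpropanoate | CCOC(=O)C[C@@H](c1ccccc1)O | starting material
2 | (3S)-3-hydroxy-N-methoxy-N-methyl-3-phenylpropanamide | CON(C)C(=O)C[C@@H](c1ccccc1)O | intermediate
3 | methyl 2-methyl-3-oxobutanoate (methyl 2-methylacetoacetate, racemic) | COC(=O)C(C)C(C)=O | starting material
4 | dilithium dianion of 3 (dilithium 1-methoxy-2-methylbuta-1,3-diene-1,3-diolate) | COC([O-])=C(C)C([O-])=C.[Li+].[Li+] | intermediate (not isolated)
5 | methyl (7S)-7-hydroxy-2-methyl-3,5-dioxo-7-phenylheptanoate (both C2 epimers, keto–enol mixture) | COC(=O)C(C)C(=O)CC(=O)C[C@@H](c1ccccc1)O | intermediate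
6 | methyl 2-[(2S)-4-oxo-2-phenyl-3,4-dihydro-2H-pyran-6-yl]propanoate (both epimers at the propanoate carbon) | COC(=O)C(C)C1=CC(=O)C[C@@H](c2ccccc2)O1 | intermediate
7 | methyl 2-[(2S)-5-iodo-4-oxo-2-phenyl-3,4-dihydro-2H-pyran-6-yl]propanoate | COC(=O)C(C)C1=C(I)C(=O)C[C@@H](c2ccccc2)O1 | intermediate
8 | ethyl 2-hydroxypropanoate (racemic ethyl lactate) | CCOC(=O)C(C)O | starting material
9 | 1-bromo-3-methylbut-2-ene (prenyl bromide) | CC(C)=CCBr | starting material
10 | ethyl 2-[(3-methylbut-2-en-1-yl)oxy]propanoate (racemic) | CCOC(=O)C(C)OCC=C(C)C | intermediate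
11 | 2-[(3-methylbut-2-en-1-yl)oxy]propanal (racemic) | O=CC(C)OCC=C(C)C | intermediate
12 | methyl 2-[(2S)-5-{1-hydroxy-2-[(3-methylbut-2-en-1-yl)oxy]propyl}-4-oxo-2-phenyl-3,4-dihydro-2H-pyran-6-yl]propanoate (mixture at the three side-chain centres) | COC(=O)C(C)C1=C(C(O)C(C)OCC=C(C)C)C(=O)C[C@@H](c2ccccc2)O1 | intermediate
13 | methyl 2-[(2S)-5-{2-[(3-methylbut-2-en-1-yl)oxy]propanoyl}-4-oxo-2-phenyl-3,4-dihydro-2H-pyran-6-yl]propanoate (mixture at the two CH(Me) carbons) | COC(=O)C(C)C1=C(C(=O)C(C)OCC=C(C)C)C(=O)C[C@@H](c2ccccc2)O1 | intermediate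
14 | enol lactone: (2S)-8-methyl-5-{1-[(3-methylbut-2-en-1-yl)oxy]ethyl}-2-phenyl-2,3-dihydro-4H,7H-pyrano[4,3-b]pyran-4,7-dione | O=C1OC(C(C)OCC=C(C)C)=C2C(=O)C[C@@H](c3ccccc3)OC2=C1C | intermediate (not isolated)
15 | ketene enolate: DBU-H+ salt of (2S)-5-{1-oxido-2-[(3-methylbut-2-en-1-yl)oxy]prop-1-en-1-yl}-6-(1-oxoprop-1-en-2-yl)-2-phenyl-2,3-dihydro-4H-pyran-4-one | O=C=C(C)C1=C(C([O-])=C(C)OCC=C(C)C)C(=O)C[C@@H](c2ccccc2)O1.C1CCC2=[NH+]CCCN2CC1 | intermediate (not isolated)
16 | dienone: (2S)-5-hydroxy-6,8-dimethyl-6-[(3-methylbut-2-en-1-yl)oxy]-2-phenyl-2,3-dihydro-4H-chromene-4,7(6H)-dione (both C6 epimers) | CC1(OCC=C(C)C)C(=O)C(C)=C2C(=C1O)C(=O)C[C@@H](c3ccccc3)O2 | intermediate (not isolated)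
17 | CNP0322161.1: (2S)-2-phenyl-2,3-dihydropyran-4-one fused at C5=C6 (ketone side on C5, ring oxygen on C6) of a 4-hydroxy-1,3,7,7-tetramethylbicyclo[2.2.2]oct-5-en-2-one whose C3–O–CH2–C8 unit forms the tetrahydrofuran; cage centres C1 R, C3 S, C4 R, C8 R | CC1(C)[C@@H]2CO[C@]3(C)C(=O)[C@@]1(C)C1=C(C(=O)C[C@@H](c4ccccc4)O1)[C@]23O | target

**Step count and risks**
Total steps: 9. Longest linear sequence: 7 steps (1 → 2 → 5 → 6 → 7 → 12 → 13 → 17).

Most likely to fail:

1. Step 9. What may go wrong: base-induced E1cB opening of the dihydropyranone ring (loss of the C2 configuration) or retro-Claisen deacylation outrunning the C-acylation, and the absence of facial control at the new quaternary carbon. The fallback sets out from 13 and comes back at 17; it introduces the phenyl-bearing stereocentre last. Compound 13 is opened on purpose with excess DBU in toluene–MeOH to its cinnamoyl isomer, ring-opened triketo ester F1, in which the phenyl-bearing stereocentre is gone. The same base then effects the Claisen cyclisation to racemic cinnamoyl dienone F2, which after acidification and heating undergoes the same intramolecular Diels–Alder reaction to racemic cage chalcone F3. An enantioselective intramolecular oxa-Michael addition of the enol to the cinnamoyl group, catalysed by a cinchona-derived bifunctional thiourea of the appropriate hand, then closes the (2S)-pyranone, and the two cage diastereomers are separated to give 17.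

2. Step 7. What may go wrong: protonation of the alkenylchromium intermediate by the acidic propanoate C–H (net reductive loss of iodine) and lactonisation of the new alkoxide onto the methyl ester. The fallback sets out from 7 and 10 and comes back at 13, skipping 12 and step 8; a neutral Stille acylation replaces the chromium chemistry. Ester 10 is saponified with LiOH to 2-[(3-methylbut-2-en-1-yl)oxy]propanoic acid F4 and converted with oxalyl chloride into acid chloride F5. Iodide 7 is stannylated with Me6Sn2 and Pd(PPh3)4 (zerovalent palladium) to alkenylstannane F6, and palladium-catalysed coupling of F6 with F5 gives ketone 13 directly.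

3. Step 4. What may go wrong: electrophilic iodination at the enolisable propanoate carbon instead of C5, or over-iodination. The fallback sets out from 6 and comes back at 13, skipping 7 and 12; C5 is made nucleophilic as an enaminone instead of being halogenated. Pyrrolidine adds to C6 of 6 and opens the ring to δ-hydroxy enaminone F7, and the hydroxyl is silylated (TESCl, imidazole) to silyl ether F8. The enaminone α-carbon is then C-acylated with acid chloride F5 (Et3N) to give C-acylated enaminone F9, and aqueous TFA removes the silyl group and recloses the pyranone with loss of pyrrolidine to give 13.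

**Further compounds**
F1 | step 9 | methyl (6E)-3-hydroxy-2-methyl-4-{2-[(3-methylbut-2-en-1-yl)oxy]propanoyl}-5-oxo-7-phenylhepta-3,6-dienoate (ring-opened cinnamoyl isomer of 13, one enol drawn) | COC(=O)C(C)C(O)=C(C(=O)/C=C/c1ccccc1)C(=O)C(C)OCC=C(C)C
F2 | step 9 | racemic 3,5-dihydroxy-2,6-dimethyl-6-[(3-methylbut-2-en-1-yl)oxy]-4-[(2E)-3-phenylprop-2-enoyl]cyclohexa-2,4-dien-1-one | CC1(OCC=C(C)C)C(=O)C(C)=C(O)C(C(=O)/C=C/c2ccccc2)=C1O
F3 | step 9 | racemic cage chalcone: cage of 17 with an enolic OH on C6 and an (E)-cinnamoyl group on C5 (one enantiomer drawn) | CC1(C)[C@@H]2CO[C@]3(C)C(=O)[C@@]1(C)C(O)=C(C(=O)/C=C/c1ccccc1)[C@]23O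
F4 | step 7 | 2-[(3-methylbut-2-en-1-yl)oxy]propanoic acid (racemic) | CC(OCC=C(C)C)C(=O)O
F5 | step 7 | 2-[(3-methylbut-2-en-1-yl)oxy]propanoyl chloride (racemic) | CC(OCC=C(C)C)C(=O)Cl
F6 | step 7 | methyl 2-[(2S)-4-oxo-2-phenyl-5-(trimethylstannyl)-3,4-dihydro-2H-pyran-6-yl]propanoate | COC(=O)C(C)C1=C([Sn](C)(C)C)C(=O)C[C@@H](c2ccccc2)O1
F7 | step 4 | methyl (7S)-7-hydroxy-2-methyl-5-oxo-7-phenyl-3-(pyrrolidin-1-yl)hept-3-enoate | COC(=O)C(C)C(N1CCCC1)=CC(=O)C[C@@H](c2ccccc2)O
F8 | step 4 | methyl (7S)-2-methyl-5-oxo-7-phenyl-3-(pyrrolidin-1-yl)-7-(triethylsilyloxy)hept-3-enoate | COC(=O)C(C)C(N1CCCC1)=CC(=O)C[C@@H](c2ccccc2)O[Si](CC)(CC)CC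
F9 | step 4 | methyl (7S)-2-methyl-4-{2-[(3-methylbut-2-en-1-yl)oxy]propanoyl}-5-oxo-7-phenyl-3-(pyrrolidin-1-yl)-7-(triethylsilyloxy)hept-3-enoate | COC(=O)C(C)C(N1CCCC1)=C(C(=O)C(C)OCC=C(C)C)C(=O)C[C@@H](c2ccccc2)O[Si](CC)(CC)CC
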